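The reading comes at 50 min, so I ask first whether this flask has come to rest by then.

solid substrate 0.0020 M; reagent 2.50 equiv; time 50 min

    starting material + reagent ⇌ intermediate (K1 = 558 M⁻¹, k1 = 1.39 M⁻¹ s⁻¹)
    intermediate ⇌ target + by-product (K2 = 0.013 M, k2 = 0.0125 s⁻¹)
    solid substrate ⇌ starting material, rate k3*(cs3 - [starting material]) while solid is left; crystals form when [starting material] > cs3 (cs3 = 1.7 mM, k3 = 0.0121 s⁻¹)
    target ⇌ isomer of the product (K4 = 0.514, k4 = 0.0420 s⁻¹)

- given per volume of solution although it is solid: solid substrate
- at the start none of the solid substrate is in solution
- what has only dissolved of solid substrate counts as not reacted
- the reaction counts as stopped when no species that holds the solid substrate changes by six tenths of a point or more over the second half of the time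
- run time (flask): 50 min

* which holds at 50 min: what has brought the reaction to rest, or that it has not come to rest (for what has run out or reacted, a solid counts together with what of it has only dissolved) (forward and back rates have come level / it is still moving / the reagent has run out first / all of the solid substrate has reacted)
* part of the solid substrate that has turned into other species by 50 min (what has only dissolved does not count)
* the target standing at 50 min, as a percentage of the solid substrate charged

Step one has a forward half-life of 1.7 min at the charged concentrations and step two has one of 0.924 min. The target and isomer pair relaxes in 0.0934 min, and dissolving the charge takes 1.62 min at the fastest. Each of these is shorter than the run, so I reckon the flask at rest.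

Each by-product stands beside one target or one isomer. The steps therefore multiply into what I carry, the overall constant K: c(by-product) squared over c(starting material)·c(reagent) at rest.

K = 558 M⁻¹ × 0.013 M × (1 + 0.514) = 11.0

For the stages with step two I take the reagent at its excess, e = 3.00 mM, which makes intermediate s = 1.67 times c(starting material). The balance on the charge is then a quadratic in the root of c(starting material):

c(starting material)·(1 + s) + √(K·e·c(starting material)) = 0.0020 M

I build it up in stages:

- **Step one by itself:** e does not apply here, so I solve the bound amount x exactly from the constant of step one, with x taken off both charges. This gives x = 1.34 mM, reagent at 3.66 mM and conversion at 67.0%.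
- **Adding step two:** K is 7.25, c(starting material) falls to 0.127 mM, and conversion rises to 93.7%.
- **Adding the isomer:** K takes its full value, c(starting material) falls to 0.0931 mM, and conversion reaches 95.3%. The by-product is 1.75 mM, and target is 57.8% of the charge.
- **Adding the solid:** this gives a delay and no new number, since that c(starting material) is lower than the solubility.

The forecast says “the flask sits at chemical equilibrium” and gives forward and back rates have come level, with 95.5% conversion (94.5% to 96.5%) and 57.9% target (56.5% to 59.5%). My own two figures are 95.3% and 57.8%.

The simulation gives forward and back rates have come level, with 95.5% conversion and 57.9% target. Step one relaxes in 1.67 min at the end, shorter than the run, and target reads 57.7% at 25.0 min and 57.9% at 50.0 min. The end readings of this flask put the quotient of K at 11.0. The forecast stops holding with less reagent: target has moved by 5 points at 1.32 equiv. In the neighbour flask with 0.620 equiv, where reagent is the limiting reagent and 10.4% of it is left, target stands at 34.8%, and the same quotient reads 9.68.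

Its constants stand for no real mixture; no experiment stands behind them.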